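At early times teal gives 0.6% target against 5.8% other capture product, and the question is what a late start of the substrate does to that split.

| flask | substrate | second nucleophile | solid first nucleophile | temperature | remark | time |
|---|---|---|---|---|---|---|
| teal | 20 mM | 24 mM | 20 mM | 55 °C | run made earlier |  |
| green | 20 mM | 12 mM | 20 mM | 66 °C | run made earlier |  |
| red | 20 mM | 48 mM | 20 mM | 55 °C | run made earlier |  |
| dusk | 20 mM | 24.0 mM (fed, over 10 min) | 20.0 mM | 60 °C | all else is in the flask from the start; the feed brings no volume worth counting | 25 min |
| summer | 20 mM | 24.0 mM | 20.0 mM | 60 °C | everything together at the start | 25 min |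
| autumn | 20 mM | 24.0 mM (fed, over 10 min) | 20.0 mM |  | the addition at 20 °C, then warmed to 60 °C; the feed brings no volume worth counting | 25 min |
| winter | 20 mM (in portions, 3, over 10 min) | 24.0 mM | 20.0 mM | 60 °C | first portion at the start, last at 10 min | 25 min |

- teal (time / min: target / %, other capture product / %): 1.33: 0, 1.0; 4.00: 0.6, 5.8; 8.00: 1.8, 12.6; 10.0: 2.1, 16.1; 15.0: 4.0, 22.9
- green (time / min: target / %, other capture product / %): 2.00: 0.5, 6.9; 6.00: 3.6, 25.7; 12.0: 10.2, 43.1; 20.0: 19.5, 53.0; 25.0: 24.8, 55.4
- red (time / min: target / %, other capture product / %): 2.00: 0.4, 2.9; 4.00: 0.8, 7.6; 8.00: 0.6, 15.1; 12.0: 1.9, 21.9; 25.0: 5.3, 38.5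

(readings scatter by 0.3 percentage points)

- at the start none of the solid first nucleophile is in solution
- a reading or a percentage of target counts all its forms, free or not

1. the flask that comes out highest in share of target in target plus other capture product, or "all alike" when all lie within 1.5 percentage points (dusk / summer / autumn / winter / all alike)
2. share of target in target plus other capture product at the end, dusk
3. share of target in target plus other capture product at the end, summer
4. share of target in target plus other capture product at the end, autumn
5. share of target in target plus other capture product at the end, winter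

I read the teal table down its rows. The share of target in the two products (the selectivity) goes from 9.38% at 4.00 min to 14.9% at 15.0 min, although by then teal has spent 19.1% of its second nucleophile. I take that climb as the solid dissolving on its own clock. Against it, red with 48 mM of second nucleophile shows 15.7% captured at 8.00 min, and teal 14.4%, so that charge divides the substrate rather than hurrying it.

Captured material gives a rate of capture: 0.0209 min⁻¹ in teal and 0.0645 min⁻¹ in green. Whatever stands between substrate and products is not counted in these, so I hold them as low estimates of the substrate's rate. The Arrhenius line through them gives 0.0352 min⁻¹ at 60 °C and 3.28 × 10⁻⁴ min⁻¹ at 20 °C. By this estimate the cold addition costs autumn about 0.328% of its substrate.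

For summer and dusk that makes 9.83 min the half-capture time: the clock time, counted from the start of the flask, by which half of the substrate's turnover up to the reading is done. Winter, taken at the mean arrival of its portions, gives 13.3 min, and autumn 16.5 min. The later the half-capture time, the higher I put the share, so I commit to autumn, assuming the solid dissolves as well in the cold, which no run tests.

The forecast differs. It names winter, with 20.5%, then dusk 19%, summer 17.5% and autumn 16%: “Delaying substrate lets dissolved nucleophile build up”.

Autumn comes out highest, at 24.7%, with winter 21.5%, dusk 20.6% and summer 18.7%.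

    substrate → intermediate (k = 7.10 × 10⁻⁴ s⁻¹, Ea = 106 kJ mol⁻¹)
    first nucleophile + intermediate → target (k = 1.10 M⁻¹ s⁻¹, Ea = 50.0 kJ mol⁻¹)
    second nucleophile + intermediate → other capture product (k = 0.620 M⁻¹ s⁻¹, Ea = 64.0 kJ mol⁻¹)
    first nucleophile + target ⇌ idle adduct, settled at all times (K = 380 M⁻¹, ΔH = 51.0 kJ mol⁻¹)
    solid first nucleophile ⇌ first nucleophile, rate k5*(cs5 - [first nucleophile]) while solid is left; crystals form when [first nucleophile] > cs5 (solubility = 19.0 mM, k = 3.20 × 10⁻⁴ s⁻¹)
    crystals ⇌ target, rate k6*(cs6 - [target]) while solid is left; crystals form when [target] > cs6 (solubility = 6.50 mM, k = 0.0270 s⁻¹)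
    (constants at 60 °C)

At 10.0 min autumn holds 3.32 mM first nucleophile with 99.8% of its substrate still there, where dusk holds 1.94 mM with 65.3%. My estimated half-capture times of 9.83 min in summer, 13.3 min in winter and 16.5 min in autumn stand beside shares of 18.7%, 21.5% and 24.7%. Reckoned from the substrate left and the scheme's 0.0426 min⁻¹, autumn's half-capture time is 16.3 min at 25.0 min and 25.5 min at 1.5 h, where its share is 24.7% and 33.8%.

The earlier runs and the new flask were generated by integration with made-up constants.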